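**Two exits.** The substrate charged stayed counted: in the noon run at 120 min, self-condensation product, target and substrate together held 98.1%. So I watched two rates, the gain of self-condensation product and the gain of target. The first goes with substrate squared and the second with substrate times partner, so I took their ratio to follow substrate over partner.

| flask | substrate | partner | temperature | remark | time |
|---|---|---|---|---|---|
| noon | 20 mM | 24 mM | 75 °C | run made earlier |  |
| winter | 20 mM | 16 mM | 86 °C | run made earlier |  |
| midnight | 20 mM | 36 mM | 75 °C | run made earlier |  |
| north | 20 mM | 24.0 mM (fed, over 30 min) | 80 °C | all else is in the flask from the start; the feed brings no volume worth counting | 3.0 h |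
| south-east | 20 mM | 24.0 mM | 80 °C | everything together at the start | 3.0 h |
| east | 20 mM (fed, over 2.0 h) | 24.0 mM |  | the addition at 40 °C, then warmed to 80 °C; the feed brings no volume worth counting | 3.0 h |
| north-west | 20 mM (fed, over 2.0 h) | 24.0 mM | 80 °C | all else is in the flask from the start; the feed brings no volume worth counting | 3.0 h |

- noon (time / min: self-condensation product / %, target / %, substrate / %): 15.0: 10.3, 16.9, 68.3; 30.0: 16.7, 31.1, 50.3; 50.0: 19.7, 43.1, 35.1; 60.0: 20.1, 45.5, 30.2; 80.0: 22.8, 52.1, 23.2; 90.0: 22.2, 54.8, 20.6; 120: 23.4, 59.9, 14.8
- winter (time / h: self-condensation product / %, target / %, substrate / %): 0.133: 11.7, 15.5, 70.7; 0.333: 20.8, 29.0, 47.8; 0.667: 25.3, 41.4, 31.3; 1.00: 27.8, 47.0, 21.7; 1.33: 30.4, 51.0, 17.6; 2.00: 31.0, 55.9, 11.5; 2.50: 32.4, 57.0, 9.8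
- midnight (time / h: self-condensation product / %, target / %, substrate / %): 0.133: 6.4, 12.6, 74.4; 0.333: 11.3, 32.3, 51.8; 0.667: 14.1, 51.0, 31.2; 1.00: 15.8, 61.9, 19.8; 1.33: 16.8, 67.2, 12.9; 2.00: 16.7, 74.7, 6.7; 2.50: 17.7, 77.2, 4.4

(scatter of a reading: 0.5 percentage points)

- in percentages every species weighs as the substrate in it: one self-condensation product counts as two
- for target the crystals are counted in
- as a solid, counted per litre of solution: crystals
- the analysis behind the earlier runs scatters by 0.5 percentage points, standard deviation
- reactions considered so far: substrate + partner <-> adduct; adduct <-> target; 2 substrate -> self-condensation product; crystals <-> target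

- the flask with the highest amount of self-condensation product, in percent of the substrate charged ("all alike" if they lie within 1.5 percentage points) (north / south-east / east / north-west / all alike)
- final self-condensation product, as a percentage of the substrate charged, in north
- final self-condensation product, as a percentage of the substrate charged, in south-east
- final self-condensation product, as a percentage of the substrate charged, in east
- final self-condensation product, as a percentage of the substrate charged, in north-west

**The split.** At 30.0 min the noon run read 0.644 for self-condensation product over target, multiplied by partner over substrate as charged; I called this reading the split, a selectivity factor. The midnight run at 0.333 h read 0.630 and the winter run, at 86 °C, a lower 0.574. 80 °C lies between these temperatures, so I took the midpoint of the mean 75 °C reading and the 86 °C reading, 0.605, as the split factor at that temperature.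

**My reckoning.** South-east has the noon charge, so I expected the noon level, 23.4% at 120 min, and its split began at 0.505. In north, with 12.0 mM of partner in and substrate taken as charged, the split reads 1.01, twice that. I expected north highest and north-west lowest, because its substrate enters against the whole partner, with east beside south-east.

**The forecast.** It named north, with 33% there, 24% in south-east, 22% in east and 15% in north-west, saying of north that “substrate sits hot with little partner”.

**The result.** North gave 32.7%, south-east 23.4%, east 21.9% and north-west 14.0%.

    substrate + partner ⇌ adduct (K = 170 M⁻¹, k = 1.20 M⁻¹ min⁻¹, Ea = 79.0 kJ mol⁻¹, ΔH = −20.0 kJ mol⁻¹)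
    adduct ⇌ target (K = 19.0, k = 0.530 min⁻¹, Ea = 89.0 kJ mol⁻¹, ΔH = −16.0 kJ mol⁻¹)
    2 substrate → self-condensation product (k = 0.350 M⁻¹ min⁻¹, Ea = 62.0 kJ mol⁻¹)
    crystals ⇌ target, rate k4*(cs4 - [target]) while solid is left; crystals form when [target] > cs4 (solubility = 6.60 mM, k = 2.90 min⁻¹)
    (constants at 80 °C)

**The split again.** In north-west from 1.50 h to 2.00 h, self-condensation product gained 4.3 percentage points and target 16 points, a ratio of 0.269, while the split factor on the mean substrate and partner of those moments gives 0.269. In the neighbour of north-west charged with 6.0 mM of partner, 7.03 mM of substrate stood against 1.29 mM of partner at 3.00 h, a split of 3.30, and that flask held 41.3% of self-condensation product against 22.3% of target.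

The runs stem from a simulated flask for substances that don't exist.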